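To the colleague who asked for a quick number and guessed that the teal flask would follow the grey run to 19.5% at 80.0 min: that guess is the zero of the scale, the case in which a flask turns over the same share of its charge whatever the charge.

| flask | solid substrate | gas | remark | time |
|---|---|---|---|---|
| teal | 0.65 M | 200 mM (held) | the very flask that is asked about, followed so far |  |
| grey | 1.3 M | 200 mM (held) | run made earlier |  |
| flask | 0.65 M | 200 mM (held) |  | 80 min |

- teal (time / min: product / %, dissolved substrate / %, solid substrate / %): 1.50: 0, 7.7, 91.9; 3.00: 0.3, 14.7, 85.0; 5.00: 1.2, 20.3, 78.6; 6.00: 1.1, 23.0, 75.7; 8.00: 2.0, 26.4, 70.4; 10.0: 3.8, 30.8, 66.7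
- grey (time / min: product / %, dissolved substrate / %, solid substrate / %): 12.0: 3.0, 16.0, 81.4; 25.0: 5.6, 19.5, 74.6; 40.0: 9.1, 20.2, 69.9; 50.0: 12.4, 20.0, 67.1; 60.0: 14.8, 20.4, 65.0; 80.0: 19.5, 20.4, 59.5

(each reading ± 0.5 percentage points)

- solid substrate is a solid; its amount is given per volume of the solution
- at the start none of the solid substrate is in solution
- at the start none of the gas is in solution
- dissolved substrate means what is dissolved; the solid is not counted in it

- the product standing at 80 min, as a percentage of the solid substrate charged
- concentration of dissolved substrate in solution at 40 min, in percent of saturation
- the change that raises the amount of product at 80 min, in percent of the solid substrate charged most ("none" if none brings more than 2 percentage points) (Thursday's / Sunday's / Friday's / Tuesday's / none)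
- amount of product at 80 min, in percent of the solid substrate charged, after Sunday's

- Thursday's: doubling the dissolution coefficient of the solid substrate, all else as stated
- Sunday's: doubling the transfer coefficient of the gas, all else as stated
- Friday's: doubling the solubility of the solid substrate, all else as stated
- Tuesday's: doubling the saturation concentration of gas, all else as stated

The shares disagree with that zero. Dissolved substrate is 30.8% in the teal run at 10.0 min and 16.0% in the grey run at 12.0 min, though grey holds twice the charge. In molarity they nearly agree, at 200 mM and 208 mM. So I read teal's solution as grey's solution, and I carry molarity instead of share: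

grey product × grey charge = 254 mM

This is the output, the molarity of product made by that time over standing solid. Grey's product and dissolved substrate together take 519 mM, less than teal's charge of 0.65 M, so I expect teal to hold solid at that time. My number follows:

output ÷ charge = 39.0%

The forecast gives 39%, 91%, Tuesday's and 44%, saying “Doubling gas transfer should therefore give a modest gain”.

The flask gives 39.4%, 90.9% and Tuesday's, which adds 38 percentage points.

    solid substrate ⇌ dissolved substrate, rate k1*(cs1 - [dissolved substrate]) while solid is left; crystals form when [dissolved substrate] > cs1 (solubility = 0.290 M, k = 7.84 h⁻¹)
    dissolved substrate + reagent → product (k = 171 M⁻¹ h⁻¹)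
    gas ⇌ reagent, rate k3*(csat - [reagent]) (kL = 1.00 h⁻¹)

The two part at Sunday's doubling of the transfer coefficient of the gas: it gives 75.8% against the forecast's 44%, and adds 36 points, more than Thursday's 0.14 points or Friday's 0.65 points, so in this flask the passage of gas into reagent behaves as the rate-limiting step. The output also serves the neighbour flask charged with 2.6 M: 254 mM over that charge is 9.77%, and that neighbour holds 9.84% of product at 80 min. This flask has not come to rest at 80 min, with 19.8% solid substrate and 40.8% dissolved substrate. Its unmade 394 mM exceeds its output so far, 256 mM. At ten times the time, solid and dissolved substrate stand at 0% and 0%, and product at 100%.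

The earlier runs and the new flask come from a simulation with constants of no real substance.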